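The retrosynthesis first removes the two phenol benzyl groups. It then cuts C1–O, C5–O, C2–O3 and C6–O7 together, which opens ring A (C1–C2–O3–C4–C5) and ring B (C5–C6–O7–C8–C1) to a flat, achiral (2E,3E)-diene diol. Cutting C1=C2 and C5=C6 leads back to dimethyl succinate and two O-benzylvanillin units.
Enabling feature: on C1–C2 (and C5–C6) a tertiary hydroxyl sits next to a benzylic ring oxygen with the aryl group cis to that hydroxyl, and C1 (C5) also carries the oxymethylene C8 (C4). This pattern results when the epoxide of an (E)-allylic alcohol is opened with inversion at its benzylic carbon.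
Forward order: succinate supplies C4–C5–C1–C8, two Stobbe condensations add C2 and C6 with their arenes, and ester reduction gives the diene diol. Rings A and B then close one after the other in a single flask, and debenzylation ends the route.
Stereochemistry: all four stereocentres arise in the key step. C1 and C5 come from tartrate-controlled oxygen delivery, C2 and C6 from the (E)-alkene geometry combined with inversion.

Key step: step 7

Remark: the locants of the 3,7-dioxabicyclo[3.3.0]octane are also used for the open-chain precursors. C1 and C5 are the ring-fusion carbons, C2 and C6 the benzylic carbons, and C4 and C8 the methylenes. Ar = 4-benzyloxy-3-methoxyphenyl.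
Assumption: the sense of induction is taken from (E)-2-substituted cinnamyl alcohols, which give (2S,3S)-epoxy alcohols with L-(+)-tartrates. Applied to the diene diol this means 1S,2S,5S,6S in the bis-epoxide. After inversion at C2 and C6 it becomes 1S,2R,5S,6R in the bicycle, which is the configuration of the target.

Step 1
Reactants: 1 vanillin; 2 benzyl bromide
Product: 3 4-benzyloxy-3-methoxybenzaldehyde
Conditions: K2CO3, DMF, 23 °C
Reagents that add atoms: none
Why: Williamson ether synthesis: the phenoxide generated by K2CO3 displaces bromide from the benzylic halide in an SN2 reaction while the aldehyde stays untouched, and the benzyl ether later withstands alkoxide, hydride and peroxide.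

Step 2
Reactants: 3 4-benzyloxy-3-methoxybenzaldehyde; 4 dimethyl succinate
Product: 5 (3E)-4-(4-benzyloxy-3-methoxyphenyl)-3-(methoxycarbonyl)but-3-enoic acid
Conditions: NaOMe, MeOH, reflux; then aq. HCl
Reagents that add atoms: none
Why: Stobbe condensation: the succinate enolate adds to the aldehyde, the resulting alkoxide lactonises onto the remote ester, and base-induced E1cB opening of that paraconic ester gives the half-ester irreversibly as its carboxylate, with the aryl group trans to the remaining ester, that is (E), because this avoids the aryl/ester clash in the elimination.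

Step 3
Reactants: 5 (3E)-4-(4-benzyloxy-3-methoxyphenyl)-3-(methoxycarbonyl)but-3-enoic acid
Product: 6 dimethyl (2E)-2-[(4-benzyloxy-3-methoxyphenyl)methylidene]butanedioate
Conditions: MeOH, H2SO4 (cat.), reflux
Reagents that add atoms: methanol, CO
Why: Fischer esterification of the unhindered, non-conjugated acid restores a diester whose remaining CH2 can be deprotonated for the second condensation, and neither the (E)-alkene nor the benzyl ether responds to catalytic acid in methanol.

Step 4
Reactants: 6 dimethyl (2E)-2-[(4-benzyloxy-3-methoxyphenyl)methylidene]butanedioate; 3 4-benzyloxy-3-methoxybenzaldehyde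
Product: 7 monomethyl (2E,3E)-2,3-bis[(4-benzyloxy-3-methoxyphenyl)methylidene]butanedioate
Conditions: NaOMe, MeOH, reflux; then aq. HCl
Reagents that add atoms: none
Why: Second Stobbe condensation: the extended enolate of 6 reacts at its alpha carbon with a second molecule of 3, and the same lactonisation and E1cB sequence installs the second arylidene group, again with aryl trans to the carbonyl group, which is the established way to (E,E)-bis(arylidene)succinic half-esters.

Step 5
Reactants: 7 monomethyl (2E,3E)-2,3-bis[(4-benzyloxy-3-methoxyphenyl)methylidene]butanedioate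
Product: 8 dimethyl (2E,3E)-2,3-bis[(4-benzyloxy-3-methoxyphenyl)methylidene]butanedioate
Conditions: MeI, K2CO3, DMF, 23 °C
Reagents that add atoms: methyl iodide, CI
Why: O-Alkylation of the carboxylate with MeI (SN2) esterifies the hindered conjugated acid under mild basic conditions that should leave both alkene geometries intact.

Step 6
Reactants: 8 dimethyl (2E,3E)-2,3-bis[(4-benzyloxy-3-methoxyphenyl)methylidene]butanedioate
Product: 9 (2E,3E)-2,3-bis[(4-benzyloxy-3-methoxyphenyl)methylidene]butane-1,4-diol
Conditions: iBu2AlH (5 equiv), CH2Cl2, −78 → 0 °C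
Reagents that add atoms: none
Why: 1,2-Reduction of alpha,beta-unsaturated esters with iBu2AlH stops cleanly at the allylic alcohol without conjugate reduction, so both (E)-alkenes (aryl trans to CH2OH) and the benzyl ethers are carried unchanged into the diol.

Step 7
Reactants: 9 (2E,3E)-2,3-bis[(4-benzyloxy-3-methoxyphenyl)methylidene]butane-1,4-diol
Product: 12 di-O-benzylprinsepiol (1S,2R,5S,6R)-2,6-bis(4-benzyloxy-3-methoxyphenyl)-3,7-dioxabicyclo[3.3.0]octane-1,5-diol, via C2-symmetric bis-epoxide 10 (not isolated), via spiro-epoxy oxolane 11 (not isolated)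
Conditions: Ti(OiPr)4 (2.2 equiv), L-(+)-diethyl tartrate (2.6 equiv), tBuOOH (3 equiv, decane), 4 Å MS, CH2Cl2, −25 °C; then 23 °C
Reagents that add atoms: tert-butyl hydroperoxide, CC(C)(C)OO
Why: Each CH2OH of 9 exchanges onto the dimeric titanium–tartrate complex, which passes the distal oxygen of bound tBuOOH to one face of the adjacent trisubstituted alkene (Sharpless asymmetric epoxidation), and the (2S,3S) sense known for (E)-2-substituted cinnamyl alcohols with L-(+)-tartrate corresponds here to 1S and 5S in bis-epoxide 10. On warming, the tetravalent titanium still chelated by each epoxy alkoxide polarises the benzylic C–O bond and the hydroxymethyl oxygen of the other half attacks C2 (then C6) from the rear, the closest known reaction types being the titanium-alkoxide-assisted C3 opening of 2,3-epoxy alcohols and the acid-promoted cyclisation of 3,4-epoxy alcohols that carry an aryl group on the far carbon. Ring A (O3–C2 bond, giving 11) and ring B (O7–C6 bond, giving 12) each close in the 5-endo-tet mode, which should win over the 4-exo alternative at C1 or C5 because positive charge builds up only at the aryl-bearing carbon and an oxetane would be strained. C1 and C5 are fixed by the tartrate-controlled face selection and keep their C–O bonds, whereas C2 and C6 follow from the (E) geometry plus inversion, which places each aryl group cis to the neighbouring tertiary hydroxyl on the convex face, and a looser, cation-like opening should lead to the same exo arrangement because it is also the less crowded one. The step needs enantioface selectivity at two homotopic alkenes, benzylic regioselectivity and intramolecular capture ahead of isopropanol: the first is secured by a full equivalent of chiral complex per directing hydroxyl, the second by the electron-rich arene and the third by the five-ring proximity of the internal nucleophile. Because both halves are selected independently, most of the residual facial error should end in a diastereomeric meso series that cannot reach a cis-fused bicycle and is separated, so the enantiomeric purity of 12 should exceed that of a single epoxidation.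

Step 8
Reactants: 12 di-O-benzylprinsepiol
Product: 13 prinsepiol (1S,2R,5S,6R)-2,6-bis(4-hydroxy-3-methoxyphenyl)-3,7-dioxabicyclo[3.3.0]octane-1,5-diol
Conditions: H2 (1 atm), 10% Pd/C, EtOAc–MeOH, 23 °C, stopped after uptake of two equivalents of H2
Reagents that add atoms: none
Why: Catalytic hydrogenolysis: the unhindered O-benzyl bonds of the aryl benzyl ethers are cleaved much faster than the ring C2–O3 and C6–O7 bonds, which are shielded by the adjacent fully substituted carbons, and no stereocentre takes part.

Compound list
1 | vanillin | COc1cc(C=O)ccc1O | starting material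
2 | benzyl bromide | BrCc1ccccc1 | starting material
3 | 4-benzyloxy-3-methoxybenzaldehyde | COc1cc(C=O)ccc1OCc1ccccc1 | intermediate
4 | dimethyl succinate | COC(=O)CCC(=O)OC | starting material
5 | (3E)-4-(4-benzyloxy-3-methoxyphenyl)-3-(methoxycarbonyl)but-3-enoic acid | COC(=O)/C(CC(=O)O)=C/c1ccc(OCc2ccccc2)c(OC)c1 | intermediate
6 | dimethyl (2E)-2-[(4-benzyloxy-3-methoxyphenyl)methylidene]butanedioate | COC(=O)/C(CC(=O)OC)=C/c1ccc(OCc2ccccc2)c(OC)c1 | intermediate
7 | monomethyl (2E,3E)-2,3-bis[(4-benzyloxy-3-methoxyphenyl)methylidene]butanedioate | COC(=O)/C(=C/c1ccc(OCc2ccccc2)c(OC)c1)/C(=C\c1ccc(OCc2ccccc2)c(OC)c1)C(=O)O | intermediate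
8 | dimethyl (2E,3E)-2,3-bis[(4-benzyloxy-3-methoxyphenyl)methylidene]butanedioate | COC(=O)/C(=C/c1ccc(OCc2ccccc2)c(OC)c1)/C(=C\c1ccc(OCc2ccccc2)c(OC)c1)C(=O)OC | intermediate
9 | (2E,3E)-2,3-bis[(4-benzyloxy-3-methoxyphenyl)methylidene]butane-1,4-diol | OC/C(=C/c1ccc(OCc2ccccc2)c(OC)c1)/C(=C\c1ccc(OCc2ccccc2)c(OC)c1)CO | intermediate
10 | [(2S,2'S,3S,3'S)-3,3'-bis(4-benzyloxy-3-methoxyphenyl)-2,2'-bioxirane-2,2'-diyl]dimethanol | OC[C@@]1(O[C@H]1c2ccc(OCc3ccccc3)c(OC)c2)[C@@]4(CO)O[C@H]4c5ccc(OCc6ccccc6)c(OC)c5 | intermediate
11 | (2S,3S,6R,7S)-2,6-bis(4-benzyloxy-3-methoxyphenyl)-7-(hydroxymethyl)-1,5-dioxaspiro[2.4]heptan-7-ol (ring A closed, C5–C6 still an epoxide) | OC[C@]1(O)[C@@H](c2ccc(OCc3ccccc3)c(OC)c2)OC[C@@]14O[C@H]4c5ccc(OCc6ccccc6)c(OC)c5 | intermediate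
12 | di-O-benzylprinsepiol, (1S,2R,5S,6R)-2,6-bis(4-benzyloxy-3-methoxyphenyl)-3,7-dioxabicyclo[3.3.0]octane-1,5-diol | COc1cc([C@H]2OC[C@]3(O)[C@@H](c4ccc(OCc5ccccc5)c(OC)c4)OC[C@]23O)ccc1OCc1ccccc1 | intermediate
13 | prinsepiol, (1S,2R,5S,6R)-2,6-bis(4-hydroxy-3-methoxyphenyl)-3,7-dioxabicyclo[3.3.0]octane-1,5-diol | COc1cc([C@H]2OC[C@]3(O)[C@@H](c4ccc(O)c(OC)c4)OC[C@]23O)ccc1O | target

Total step count: 8. Longest linear sequence: 8 steps (1 to 13).

Steps most likely to fail

**Step 7.**
- The first electron-rich epoxide may open before the second alkene has been oxidised. This uses up the primary allylic hydroxyl that the chiral complex needs for the second delivery.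
- Further threats are capture of the benzylic position by isopropanol or hydroperoxide, ionisation towards the allylic C1 position, and erosion of face selectivity through chelation of titanium by the diol.
- The fallback sets out from 9 and rejoins the route at 11. It separates the two oxidations and puts the second one under substrate control.
- The titanium–tartrate system with a single equivalent of tBuOOH, followed by warming, should stop at the ring A monocycle (2R,3S,4Z)-2-(4-benzyloxy-3-methoxyphenyl)-4-[(4-benzyloxy-3-methoxyphenyl)methylidene]-3-(hydroxymethyl)oxolan-3-ol F1.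
- VO(acac)2 and tBuOOH in CH2Cl2 at 0 °C should then deliver oxygen to the face of C5=C6 that is syn to the tertiary allylic C1 hydroxyl (hydroxyl-directed epoxidation). This gives 11, and catalytic camphorsulfonic acid closes ring B to 12.

**Step 4.**
- The second condensation takes place at a hindered, extended enolate. It may be slow, suffer retro-aldol reversal and saponification, and lose part of the alkene geometry through reversible methoxide addition.
- The fallback sets out from 3 and comes back at 8. It forms the central C1–C5 bond last instead of the two C=C bonds.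
- Wittig olefination of 3 with Ph3P=C(Br)CO2Me in CH2Cl2 should give methyl (2Z)-3-(4-benzyloxy-3-methoxyphenyl)-2-bromoprop-2-enoate F2, with aryl cis to bromine.
- Reductive homocoupling with zerovalent nickel made in the flask from NiCl2(PPh3)2, Zn and Et4NI in THF at 50 °C joins the two sp2 carbons with retention of geometry and gives 8. This replaces steps 2 to 5.

**Step 8.**
- Once the phenols are free, hydrogenolytic opening of ring A or ring B at the benzylic C2–O3 or C6–O7 bond may compete with the removal of the second benzyl group.
- The fallback sets out from 8 and comes back at 13. It exchanges the protecting group before the rings exist, so that no reductive step touches the bicycle.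
- BCl3 with pentamethylbenzene in CH2Cl2 at −78 °C should give dimethyl (2E,3E)-2,3-bis[(4-hydroxy-3-methoxyphenyl)methylidene]butanedioate F3.
- tBuMe2SiCl and imidazole in DMF then give the bis(silyl ether) dimethyl (2E,3E)-2,3-bis{[4-(tert-butyldimethylsilyloxy)-3-methoxyphenyl]methylidene}butanedioate F4.
- iBu2AlH gives (2E,3E)-2,3-bis{[4-(tert-butyldimethylsilyloxy)-3-methoxyphenyl]methylidene}butane-1,4-diol F5.
- The conditions of step 7 give di-O-(tert-butyldimethylsilyl)prinsepiol F6.
- Bu4NF buffered with AcOH in THF at 0 °C releases 13.

Further compounds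
F1 | step 7 | (2R,3S,4Z)-2-(4-benzyloxy-3-methoxyphenyl)-4-[(4-benzyloxy-3-methoxyphenyl)methylidene]-3-(hydroxymethyl)oxolan-3-ol | OC[C@]1(O)[C@@H](c2ccc(OCc3ccccc3)c(OC)c2)OC/C1=C/c4ccc(OCc5ccccc5)c(OC)c4
F2 | step 4 | methyl (2Z)-3-(4-benzyloxy-3-methoxyphenyl)-2-bromoprop-2-enoate | COC(=O)/C(Br)=C/c1ccc(OCc2ccccc2)c(OC)c1
F3 | step 8 | dimethyl (2E,3E)-2,3-bis[(4-hydroxy-3-methoxyphenyl)methylidene]butanedioate | COC(=O)/C(=C/c1ccc(O)c(OC)c1)/C(=C\c1ccc(O)c(OC)c1)C(=O)OC
F4 | step 8 | dimethyl (2E,3E)-2,3-bis{[4-(tert-butyldimethylsilyloxy)-3-methoxyphenyl]methylidene}butanedioate | COC(=O)/C(=C/c1ccc(O[Si](C)(C)C(C)(C)C)c(OC)c1)/C(=C\c1ccc(O[Si](C)(C)C(C)(C)C)c(OC)c1)C(=O)OC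
F5 | step 8 | (2E,3E)-2,3-bis{[4-(tert-butyldimethylsilyloxy)-3-methoxyphenyl]methylidene}butane-1,4-diol | OC/C(=C/c1ccc(O[Si](C)(C)C(C)(C)C)c(OC)c1)/C(=C\c1ccc(O[Si](C)(C)C(C)(C)C)c(OC)c1)CO
F6 | step 8 | di-O-(tert-butyldimethylsilyl)prinsepiol | COc1cc([C@H]2OC[C@]3(O)[C@@H](c4ccc(O[Si](C)(C)C(C)(C)C)c(OC)c4)OC[C@]23O)ccc1O[Si](C)(C)C(C)(C)C
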